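**Two products, one ratio.** The target's share of target plus over-reaction product is set by the ratio of the two. Early on, target grows with time, while over-reaction product grows with [reagent] × [target] × time. The ratio therefore rises with [reagent] × time, and [starting material] cancels.

| flask | starting material | reagent | protic impurity | temperature | remark | time |
|---|---|---|---|---|---|---|
| north-west | 0.050 M | 0.040 M | 5 mM | 10 °C | run made earlier |  |
| south-west | 0.025 M | 0.040 M | 5 mM | 25 °C | run made earlier |  |
| north | 0.10 M | 0.040 M | 5 mM | 10 °C | run made earlier |  |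
| north-east | 0.050 M | 0.060 M | 5 mM | 25 °C | run made earlier |  |
| Wednesday's | 0.050 M | 0.0400 M | 5.00 mM | 25 °C | everything together at the start | 2.0 d |
| Tuesday's | 0.050 M (fed, over 40 h) | 0.0400 M | 5.00 mM | 25 °C | all else is in the flask from the start; the feed brings no volume worth counting | 2.0 d |
| Monday's | 0.050 M (fed, over 40 h) | 0.0400 M | 5.00 mM |  | the addition at 5 °C, then warmed to 25 °C; the feed brings no volume worth counting | 2.0 d |
| Sunday's | 0.050 M | 0.0400 M (fed, over 40 h) | 5.00 mM | 25 °C | all else is in the flask from the start; the feed brings no volume worth counting | 2.0 d |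

| run | time / d | target / % | over-reaction product / % |
|---|---|---|---|
| north-west | 0.500 | 13.2 | 0.3 |
| north-west | 1.25 | 24.0 | 3.3 |
| north-west | 1.67 | 28.4 | 5.8 |
| north-west | 2.50 | 32.8 | 8.1 |
| north-west | 4.00 | 36.1 | 13.1 |
| south-west | 0.333 | 27.6 | 4.9 |
| south-west | 0.625 | 35.5 | 10.3 |
| south-west | 1.04 | 37.7 | 19.7 |
| south-west | 1.25 | 36.4 | 23.7 |
| south-west | 1.67 | 35.4 | 29.5 |
| south-west | 2.08 | 33.3 | 35.1 |
| south-west | 2.50 | 29.4 | 39.2 |
| north | 0.417 | 11.7 | 1.5 |
| north | 0.625 | 15.7 | 1.1 |
| north | 0.833 | 16.8 | 2.2 |
| north | 1.25 | 20.7 | 2.8 |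
| north | 2.00 | 25.9 | 3.8 |
| north | 4.00 | 26.6 | 5.9 |
| north | 5.00 | 27.5 | 5.6 |
| north-east | 0.208 | 25.4 | 3.6 |
| north-east | 0.333 | 33.3 | 7.9 |
| north-east | 0.625 | 38.9 | 15.2 |
| north-east | 1.25 | 37.8 | 25.6 |
| north-east | 2.50 | 32.6 | 37.0 |

(scatter of a reading: 0.5 percentage points)

1. the flask that comes out highest in share of target in target plus over-reaction product, or "all alike" when all lie within 1.5 percentage points (Wednesday's / Tuesday's / Monday's / Sunday's / all alike)
2. share of target in target plus over-reaction product at the end, Wednesday's
3. share of target in target plus over-reaction product at the end, Tuesday's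
4. share of target in target plus over-reaction product at the end, Monday's
5. share of target in target plus over-reaction product at the end, Sunday's

- what was read earlier has a scatter of 0.5 percentage points, one standard deviation

**The number.** We scale the south-west run's first ratio by [reagent] and by hours at 25 °C, and call this the exposure number N. We count Monday's cold hours as nothing, which is our rough step, so its 8.00 h at 25 °C give N = 0.178. The share is one over one plus N, here 84.9%.

**First test.** The north-east run has twice the starting material. It reads 0.142 at its first point, where scaling gives 0.166, a gap within the scatter on so small a reading.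

**Second end.** Wednesday's exposes the flask for 2.0 d, so N = 1.07 at steady reagent, but reagent falls. The south-west run's turnover, scaled to Wednesday's, gives 2.95 reagent lifetimes. Averaging an exponential fall multiplies N by 0.321, giving 0.342 and a share of 74.5%. So one number is not enough here, and it gives us no figure for the feeds.

**The forecast.** It gives 67%, 62%, 80% and 74% for Wednesday's, Tuesday's, Monday's and Sunday's, with Monday's highest. It says of Monday's that it “stops unfinished”. Its Wednesday's figure lies below ours.

**The flasks.** Monday's comes highest, at 83.5%, with 67.4%, 67.1% and 75.1% for Wednesday's, Tuesday's and Sunday's.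

    starting material + reagent ⇌ target + by-product (K = 13.0, k = 0.0245 L mol⁻¹ min⁻¹, Ea = 63.0 kJ mol⁻¹, ΔH = −8.00 kJ mol⁻¹)
    reagent + target → over-reaction product (k = 0.0168 L mol⁻¹ min⁻¹, Ea = 61.0 kJ mol⁻¹)
    starting material + protic impurity → quenched substrate (k = 0.0952 L mol⁻¹ min⁻¹, Ea = 72.0 kJ mol⁻¹)
    (constants at 25 °C)

**Number tested.** Monday's ratio stands at 0.197 against N of 0.178, a share of 83.5% against our 84.9%. Wednesday's ratio stands at 0.484 against 0.342, so our 74.5% for Wednesday's lies 7.1 percentage points above the flask. In Tuesday's, the target's half-life against over-reaction is 1.1 d at 1.05 d and longer, 2.9 d, at 2.00 d. By then Tuesday's reagent stands at 24.3% of its charge.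

The readings are calculated for an exercise; noise was put on by code.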